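**Plan**
Retrosynthesis: the C2–Br and C3–Br bonds are cut first (back to 7-bromoindole). The pyrrole ring is then taken down to the N-Boc-indoline, and the benzene ring is cut at C3a–C4 and C7–C7a.
Enabling feature: in the six-membered ring the substituted carbons lie side by side, C3a (bond to C3), C7a (bond to N1) and C7 (Br), while C4, C5 and C6 carry only H. The C4–C5–C6–C7 strip is therefore the diene of a 2-pyrone brominated at its C3. The C3a–C7a edge, shared with the five-membered N-ring, is the C=C of a lactam-derived ketene N,O-acetal.
Forward: the five-membered ring is bought as N-Boc-pyrrolidinone. The benzene ring is annulated onto it by cycloaddition, loss of CO2 and loss of silanol. The N-ring is then dehydrogenated to the pyrrole, and C3 and C2 are brominated last.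
The C7 bromine arrives with the pyrone, so no arene substitution has to find C7.
Stereochemistry: the target has no stereocentre. The stereocentres of the racemic intermediates are transient and vanish on elimination or aromatisation.

Key step: step 5

Remark: chiral intermediates 2, 4, 8 and 9 are racemic, and one enantiomer is drawn where a relative configuration is defined. Pyrone numbering is used for 1–5 and indole numbering from 8 onward.

Step 1
Reactants: 1 5,6-dihydro-2H-pyran-2-one
Product: 3 3-bromo-5,6-dihydro-2H-pyran-2-one, via trans-3,4-dibromolactone 2 (not isolated)
Conditions: Br2 (1.05 equiv), CH2Cl2, 0 °C to rt; then Et3N (1.1 equiv), 0 °C to rt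
Reagents that add atoms: bromine, BrBr
Why: Bromination–dehydrobromination: anti addition of Br2 to C3=C4 gives racemic trans-dibromide 2, from which Et3N removes the acidic C3–H and expels the C4 bromide (E1cB type), erasing both transient stereocentres and leaving bromine on the α-carbon.

Step 2
Reactants: 3 3-bromo-5,6-dihydro-2H-pyran-2-one
Product: 4 3,5-dibromo-5,6-dihydro-2H-pyran-2-one
Conditions: NBS (1.05 equiv), (BzO)2 (cat.), CCl4 (or PhCF3), reflux
Reagents that add atoms: N-bromosuccinimide, O=C1CCC(=O)N1Br
Why: Wohl–Ziegler bromination: hydrogen abstraction occurs only at C5, the sole allylic position, and the new stereocentre is racemic and disappears in step 3.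

Step 3
Reactants: 4 3,5-dibromo-5,6-dihydro-2H-pyran-2-one
Product: 5 3-bromo-2H-pyran-2-one
Conditions: Et3N (1.2 equiv), CH2Cl2, rt
Reagents that add atoms: none
Why: Base-induced 1,2-dehydrobromination (E2) across C5–C6 is driven by formation of the fully conjugated 2-pyrone, while the vinylic C3–Br bond is inert to Et3N.

Step 4
Reactants: 6 tert-butyl 2-oxopyrrolidine-1-carboxylate
Product: 7 tert-butyl 5-[(tert-butyldimethylsilyl)oxy]-2,3-dihydro-1H-pyrrole-1-carboxylate
Conditions: TBSOTf (1.2 equiv), Et3N (2 equiv), CH2Cl2, 0 °C to rt; pentane extraction, no contact with acid
Reagents that add atoms: tert-butyldimethylsilyl trifluoromethanesulfonate, CC(C)(C)[Si](C)(C)OS(=O)(=O)C(F)(F)F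
Why: Soft enolisation: the silyl triflate activates the imide-like lactam carbonyl, Et3N removes the acidified α-hydrogen, and the hard, bulky silicon ends up on oxygen, as is known for imides and N-acyl lactams, with the ring fixing the alkene geometry.

Step 5
Reactants: 5 3-bromo-2H-pyran-2-one; 7 tert-butyl 5-[(tert-butyldimethylsilyl)oxy]-2,3-dihydro-1H-pyrrole-1-carboxylate
Product: 10 tert-butyl 7-bromoindoline-1-carboxylate, via bridged lactone cycloadduct 8 (not isolated), via silyloxy cyclohexadiene 9 (not isolated)
Conditions: 7 (2.5 equiv), BHT (cat.), PhMe (1 M), sealed tube, 110 °C; then CSA (5 mol %), rt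
Reagents that add atoms: none
Why: Proposed new method: the pyrone diene, whose LUMO is lowered by the lactone carbonyl and the C3 bromine, should combine with the electron-rich C=C of 7 in an asynchronous inverse-demand [4+2] cycloaddition in which the β-carbon of 7 (future C3a) bonds early to pyrone C6 (future C4) and the N,O-substituted carbon (future C7a) closes late onto pyrone C3 (future C7); adduct 8 then expels CO2 by retro-[4+2] at the bath temperature to give diene 9. Suprafacial addition to a ring alkene places H-3a and the silyloxy group of 9 cis, so the silanol should leave not by anti elimination but by ionisation to an N-acyliminium ion (a nitrogen-stabilised arenium ion) followed by loss of H-3a, a process that the final trace of acid completes. The closest known reaction type is the inverse-demand Diels–Alder reaction of 3-substituted 2-pyrones with ketene O,O-acetals, and of bromo-2-pyrones with vinyl and silyl enol ethers, followed by loss of CO2 and of the alcohol to give ortho-disubstituted arenes; what is new is an N-acyl silyl ketene N,O-acetal held in a ring as the two-carbon partner. The benzene ring is closed by an intermolecular [4+2] cycloaddition that makes C3a–C4 and C7–C7a in one operation on the preformed five-membered ring, so it is an annulation and not an end-to-end cyclisation. No stereocentre survives: the four of 8 and the two of 9 are erased on aromatisation, endo and exo adducts both converge on 9, and neither facial nor endo/exo control is needed. The step does need regioselectivity (7-bromo, not 4-bromo), secured by matched polarity (largest HOMO coefficient on the acetal β-carbon, largest LUMO coefficient on pyrone C6, as in the known ketene acetal cases where the acetal carbon ends up next to the pyrone C3 substituent), and it needs loss of silanol in preference to the carbamate nitrogen, secured because nitrogen is the better donor for the ionisation and stays tied into the ring.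

Step 6
Reactants: 10 tert-butyl 7-bromoindoline-1-carboxylate
Product: 11 7-bromoindoline
Conditions: TFA, CH2Cl2, 0 °C to rt; aq NaHCO3
Reagents that add atoms: none
Why: Acidolysis of the tert-butyl carbamate (loss of the tert-butyl cation as isobutene, then decarboxylation of the carbamic acid) is standard, the aryl bromide is inert, and the protonated indoline is shielded from tert-butylation.

Step 7
Reactants: 11 7-bromoindoline
Product: 12 7-bromo-1H-indole
Conditions: DDQ (1.05 equiv), PhMe, rt
Reagents that add atoms: none
Why: Quinone dehydrogenation: DDQ abstracts hydride from C2 next to nitrogen and the iminium ion loses H-3, the gain of pyrrole aromaticity driving a conversion that is routine for 7-substituted indolines.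

Step 8
Reactants: 12 7-bromo-1H-indole
Product: 14 2,3,7-tribromo-1H-indole, via 3,7-dibromo-1H-indole 13 (not isolated)
Conditions: NBS (2.05 equiv), silica gel, CH2Cl2, 0 °C to rt, dark
Reagents that add atoms: N-bromosuccinimide, O=C1CCC(=O)N1Br
Why: Electrophilic aromatic substitution: the first equivalent of NBS brominates C3, the most nucleophilic position, to give 13, and the second takes C2, the only free position left in the enamine-like pyrrole ring, while the benzo ring is deactivated by its own bromine, a 2,3-dibromination known for NH-indoles.

**Compound list**
1 | 5,6-dihydro-2H-pyran-2-one | O=C1C=CCCO1 | starting material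
2 | (±)-trans-3,4-dibromotetrahydro-2H-pyran-2-one | O=C1OCC[C@@H](Br)[C@@H]1Br | intermediate
3 | 3-bromo-5,6-dihydro-2H-pyran-2-one | O=C1OCCC=C1Br | intermediate
4 | (±)-3,5-dibromo-5,6-dihydro-2H-pyran-2-one | O=C1OCC(Br)C=C1Br | intermediate
5 | 3-bromo-2H-pyran-2-one | O=C1OC=CC=C1Br | intermediate
6 | tert-butyl 2-oxopyrrolidine-1-carboxylate | CC(C)(C)OC(=O)N1CCCC1=O | starting material
7 | tert-butyl 5-[(tert-butyldimethylsilyl)oxy]-2,3-dihydro-1H-pyrrole-1-carboxylate | CC(C)(C)OC(=O)N1CCC=C1O[Si](C)(C)C(C)(C)C | intermediate
8 | (±)-tert-butyl 7-bromo-7a-[(tert-butyldimethylsilyl)oxy]-8-oxo-2,3,3a,4,7,7a-hexahydro-1H-4,7-(epoxymethano)indole-1-carboxylate (lactone O on C4, lactone C=O on C7; drawn with the pyrrolidine ring on the side of the C5=C6 bridge) | O=C1O[C@@H]2C=C[C@@]1(Br)[C@@]1(O[Si](C)(C)C(C)(C)C)N(C(=O)OC(C)(C)C)CC[C@@H]21 | intermediate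
9 | (±)-tert-butyl 7-bromo-7a-[(tert-butyldimethylsilyl)oxy]-2,3,3a,7a-tetrahydro-1H-indole-1-carboxylate (cis-fused, H-3a and OSi cis) | CC(C)(C)OC(=O)N1CC[C@H]2C=CC=C(Br)[C@@]12O[Si](C)(C)C(C)(C)C | intermediate
10 | tert-butyl 7-bromoindoline-1-carboxylate | CC(C)(C)OC(=O)N1CCc2cccc(Br)c21 | intermediate
11 | 7-bromoindoline | Brc1cccc2CCNc12 | intermediate
12 | 7-bromo-1H-indole | Brc1cccc2cc[nH]c12 | intermediate
13 | 3,7-dibromo-1H-indole | Brc1c[nH]c2c(Br)cccc12 | intermediate
14 | 2,3,7-tribromo-1H-indole | Brc1[nH]c2c(Br)cccc2c1Br | target

**Count**
Total steps: 8.
Longest linear sequence: 7 steps (steps 1, 2, 3, 5, 6, 7, 8, from 1 to 14). The dienophile branch (step 4) joins at step 5.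

**Steps most likely to fail**

Step 5.
- The second σ-bond joins two fully substituted carbons, so the cycloaddition may be slow.
- The polar first stage may collapse by silyl transfer and opening of the pyrone ring instead of ring closure.
- The liberated silanol may consume the ketene acetal.
- Aromatisation may expel the carbamate nitrogen instead of the silanol.

Fallback (known chemistry, carbamate-directed ortho-lithiation): the benzene ring is bought instead of built. No numbered compound feeds this detour. It sets out from commercial tert-butyl indoline-1-carboxylate F1, which takes the place of both 5 and 7. s-BuLi/TMEDA in Et2O at −78 °C should remove H-7 under direction of the Boc carbonyl to give tert-butyl 7-lithioindoline-1-carboxylate F2. A quench with 1,2-dibromoethane should then deliver 10, where the route is rejoined before step 6.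

Step 8.
- Bromination may run on into the benzo ring.
- Adventitious water may divert the bromination into oxidation at C2.
- The second bromination may stall.
- The light- and acid-sensitive product may decay during isolation.

Fallback (each bromine placed by its own site-specific reaction): it sets out from 12 and comes back at the target 14.
- Boc2O/DMAP should give tert-butyl 7-bromo-1H-indole-1-carboxylate F3.
- LDA in THF at −78 °C deprotonates C2 without exchanging the aryl bromide and should give tert-butyl 7-bromo-2-lithio-1H-indole-1-carboxylate F4.
- 1,2-Dibromo-1,1,2,2-tetrachloroethane should convert F4 into tert-butyl 2,7-dibromo-1H-indole-1-carboxylate F5.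
- Methanolysis with K2CO3 in MeOH should free 2,7-dibromo-1H-indole F6.
- One equivalent of NBS in THF at low temperature should brominate the open C3 to give 14.

Step 4.
- The silyl triflate may attack the Boc group, with loss of the protecting group.
- Silylation may occur on carbon instead of oxygen.
- The acetal may hydrolyse during isolation.

Fallback (base-first enolate chemistry instead of electrophile-first activation, so that no Lewis acid meets the carbamate): it sets out from 6 and comes back at 7. LiHMDS in THF at −78 °C should give the lithium enolate of 6, F7, which is trapped on oxygen with TBSCl in THF/DMPU. After a non-aqueous work-up this should deliver 7.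

**Further compounds**
F1 | step 5 | tert-butyl indoline-1-carboxylate | CC(C)(C)OC(=O)N1CCc2ccccc21
F2 | step 5 | tert-butyl 7-lithioindoline-1-carboxylate | CC(C)(C)OC(=O)N1CCc2cccc([Li])c21
F3 | step 8 | tert-butyl 7-bromo-1H-indole-1-carboxylate | CC(C)(C)OC(=O)n1ccc2cccc(Br)c21
F4 | step 8 | tert-butyl 7-bromo-2-lithio-1H-indole-1-carboxylate | CC(C)(C)OC(=O)n1c([Li])cc2cccc(Br)c21
F5 | step 8 | tert-butyl 2,7-dibromo-1H-indole-1-carboxylate | CC(C)(C)OC(=O)n1c(Br)cc2cccc(Br)c21
F6 | step 8 | 2,7-dibromo-1H-indole | Brc1cc2cccc(Br)c2[nH]1
F7 | step 4 | lithium enolate of tert-butyl 2-oxopyrrolidine-1-carboxylate | CC(C)(C)OC(=O)N1CCC=C1[O-].[Li+]
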